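**Retrosynthetic overview**
1. Target 9 ⇐ tri-O-benzyl ether 8 by hydrogenolysis (last step).
2. 8 ⇐ flavan-4-ol 5 + (+)-catechin 6: the C4–C8 interflavan bond by dehydrative Friedel–Crafts alkylation. Rings D, E and F of the lower unit come intact from 6 with both stereocentres; C4 is set 2,4-trans by C2.
3. 5 ⇐ (2S)-flavanone 4 by ketone reduction.
4. Key disconnection: the O1–C2 bond of ring C. 4 ⇐ chalcone 3 by a catalytic enantioselective oxa-Michael ring closure, which sets C2, the only stereocentre built from achiral material.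
5. 3 ⇐ 1 + 2 (Claisen–Schmidt). Ring order: A and B bought, C closed in step 2, D/E/F attached in step 4.

Catalyst for step 2 (not a numbered compound, 10 mol%): the bifunctional iminophosphorane (BIMP) 1-[3,5-bis(trifluoromethyl)phenyl]-3-(3,3-dimethyl-1-{[tris(4-methoxyphenyl)phosphoranylidene]amino}butan-2-yl)thiourea, made beforehand from the tert-leucine-derived azide and P(4-MeOC6H4)3.

Assumption: which antipode of this catalyst gives (2S)-4 is settled in a one-time screen; both antipodes are equally accessible.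

**Step 1**
Reactants: 1 1-[4-(benzyloxy)-2-hydroxyphenyl]ethan-1-one; 2 3,4-bis(benzyloxy)benzaldehyde
Product: 3 (2E)-1-[4-(benzyloxy)-2-hydroxyphenyl]-3-[3,4-bis(benzyloxy)phenyl]prop-2-en-1-one (tri-O-benzylbutein)
Conditions: KOH (5 equiv), EtOH/H2O, rt, 36 h; then aq. HCl
Reagents that add atoms: none
Why: Claisen–Schmidt (crossed aldol) condensation of the methyl ketone enolate with a non-enolisable aldehyde gives the conjugated E-enone, and under strong base the chalcone stays open as its stable phenoxide; no stereocentre is formed.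

**Step 2**
Reactants: 3 (2E)-1-[4-(benzyloxy)-2-hydroxyphenyl]-3-[3,4-bis(benzyloxy)phenyl]prop-2-en-1-one
Product: 4 (2S)-7-(benzyloxy)-2-[3,4-bis(benzyloxy)phenyl]-2,3-dihydro-4H-chromen-4-one
Conditions: BIMP catalyst (10 mol%) of the enantiomeric series that gives (2S)-4, PhMe/CH2Cl2 3:1, −30 °C, stop at ca. 80% conversion with AcOH; recrystallise; recovered 3 recycled
Reagents that add atoms: none
Why: Proposed new method: a bifunctional iminophosphorane–thiourea superbase closing a non-activated, electron-rich 2'-hydroxychalcone by enantioselective 6-endo-trig oxa-Michael addition, not shown for this catalyst class or substrate type; the P=N base deprotonates the 2'-OH to a tight phenoxide/iminophosphonium ion pair while the thiourea N–H pair binds the enone oxygen, so the phenoxide oxygen is delivered to one face of C-β inside the chiral pocket (this forms the O1–C2 bond and ring C and sets C2 as S), and the thiourea-bound enolate is then protonated at C3 by the iminophosphonium to release the catalyst; the high basicity allows −30 °C, where the chalcone/flavanone equilibrium lies further toward flavanone and the retro-oxa-Michael (which needs C3–H removal) is slow, and the acid quench before equilibrium preserves the kinetic ee; closest known reaction types are the cinchona–thiourea oxa-Michael cyclisation of ester-activated 2'-hydroxychalcones and iminophosphorane-catalysed exo oxa-Michael cyclisations of alcohols onto unsaturated esters and amides.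

**Step 3**
Reactants: 4 (2S)-7-(benzyloxy)-2-[3,4-bis(benzyloxy)phenyl]-2,3-dihydro-4H-chromen-4-one
Product: 5 (2S,4S)-7-(benzyloxy)-2-[3,4-bis(benzyloxy)phenyl]-3,4-dihydro-2H-chromen-4-ol (2,4-cis flavan-4-ol)
Conditions: NaBH4 (1.5 equiv), THF/MeOH 4:1, −10 °C, 1 h; then H2O
Reagents that add atoms: none
Why: Borohydride 1,2-reduction of the aryl ketone with axial hydride attack gives the 2,4-cis alcohol (4S); the minor 4-epimer is harmless because C4 is ionised in step 4, and the fast low-temperature reduction of this non-phenolic flavanone outruns base-induced ring opening, so C2 is kept.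

**Step 4**
Reactants: 5 (2S,4S)-7-(benzyloxy)-2-[3,4-bis(benzyloxy)phenyl]-3,4-dihydro-2H-chromen-4-ol; 6 (+)-catechin, (2R,3S)-2-(3,4-dihydroxyphenyl)-3,4-dihydro-2H-chromene-3,5,7-triol (4 equiv)
Product: 8 (2R,3S)-8-{(2S,4R)-7-(benzyloxy)-2-[3,4-bis(benzyloxy)phenyl]-3,4-dihydro-2H-chromen-4-yl}-2-(3,4-dihydroxyphenyl)-3,4-dihydro-2H-chromene-3,5,7-triol, via flavan-4-yl cation 7 (not isolated)
Conditions: TsOH·H2O (5 mol%), HFIP/1,4-dioxane 3:1, 0 °C → rt; chromatography
Reagents that add atoms: none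
Why: SN1-type dehydrative Friedel–Crafts alkylation: acid ionises the 4-OH (lost as water) to cation 7 (stabilised by the para 7-OBn and ortho O1), the phloroglucinol ring D of free catechin attacks through C8, its more nucleophilic position, and the nucleophile enters pseudo-axially on the half-chair with the 2-aryl group equatorial, so C2 sets the new C4 centre 2,4-trans (4β, 4R); the 4α epimer and 4→6 isomer are expected as minor products and are removed by chromatography.

**Step 5**
Reactants: 8 (2R,3S)-8-{(2S,4R)-7-(benzyloxy)-2-[3,4-bis(benzyloxy)phenyl]-3,4-dihydro-2H-chromen-4-yl}-2-(3,4-dihydroxyphenyl)-3,4-dihydro-2H-chromene-3,5,7-triol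
Product: 9 (2R,3S)-2-(3,4-dihydroxyphenyl)-8-[(2S,4R)-2-(3,4-dihydroxyphenyl)-7-hydroxy-3,4-dihydro-2H-chromen-4-yl]-3,4-dihydro-2H-chromene-3,5,7-triol, that is (2S)-7,3',4'-trihydroxyflavan-(4β→8)-catechin
Conditions: H2 (1 atm), Pd(OH)2/C, THF/MeOH 1:1, rt; Sephadex LH-20
Reagents that add atoms: none
Why: Palladium-catalysed hydrogenolysis cleaves the three benzyl aryl ethers, while the cyclic C2–O1 ethers and the C4–C8 bond survive at 1 atm and room temperature; no stereocentre is touched.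

**Compound list**
1 | 1-[4-(benzyloxy)-2-hydroxyphenyl]ethan-1-one | CC(=O)c1ccc(OCc2ccccc2)cc1O | starting material
2 | 3,4-bis(benzyloxy)benzaldehyde | O=Cc1ccc(OCc2ccccc2)c(OCc2ccccc2)c1 | starting material
3 | (2E)-1-[4-(benzyloxy)-2-hydroxyphenyl]-3-[3,4-bis(benzyloxy)phenyl]prop-2-en-1-one | O=C(/C=C/c1ccc(OCc2ccccc2)c(OCc2ccccc2)c1)c1ccc(OCc2ccccc2)cc1O | intermediate
4 | (2S)-7-(benzyloxy)-2-[3,4-bis(benzyloxy)phenyl]-2,3-dihydro-4H-chromen-4-one | c1ccccc1COc1ccc2c(c1)O[C@H](c1ccc(OCc3ccccc3)c(OCc3ccccc3)c1)CC2=O | intermediate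
5 | (2S,4S)-7-(benzyloxy)-2-[3,4-bis(benzyloxy)phenyl]-3,4-dihydro-2H-chromen-4-ol | c1ccccc1COc1ccc2c(c1)O[C@H](c1ccc(OCc3ccccc3)c(OCc3ccccc3)c1)C[C@@H]2O | intermediate
6 | (+)-catechin, (2R,3S)-2-(3,4-dihydroxyphenyl)-3,4-dihydro-2H-chromene-3,5,7-triol | O[C@H]1Cc2c(O)cc(O)cc2O[C@@H]1c1ccc(O)c(O)c1 | starting material
7 | (2S)-7-(benzyloxy)-2-[3,4-bis(benzyloxy)phenyl]-3,4-dihydro-2H-chromen-4-ylium (flavan-4-yl cation) | c1ccccc1COc1ccc2c(c1)O[C@H](c1ccc(OCc3ccccc3)c(OCc3ccccc3)c1)C[CH+]2 | intermediate (not isolated)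
8 | (2R,3S)-8-{(2S,4R)-7-(benzyloxy)-2-[3,4-bis(benzyloxy)phenyl]-3,4-dihydro-2H-chromen-4-yl}-2-(3,4-dihydroxyphenyl)-3,4-dihydro-2H-chromene-3,5,7-triol | c1ccccc1COc1ccc2c(c1)O[C@H](c1ccc(OCc3ccccc3)c(OCc3ccccc3)c1)C[C@H]2c1c(O)cc(O)c2c1O[C@H](c1ccc(O)c(O)c1)[C@@H](O)C2 | intermediate
9 | (2R,3S)-2-(3,4-dihydroxyphenyl)-8-[(2S,4R)-2-(3,4-dihydroxyphenyl)-7-hydroxy-3,4-dihydro-2H-chromen-4-yl]-3,4-dihydro-2H-chromene-3,5,7-triol | Oc1ccc2c(c1)O[C@H](c1ccc(O)c(O)c1)C[C@H]2c1c(O)cc(O)c2c1O[C@H](c1ccc(O)c(O)c1)[C@@H](O)C2 | target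

**Step count and risks**
Total steps: 5. Longest linear sequence: 5 steps (1 → 3 → 4 → 5 → 8 → 9).

The three steps most likely to fail:

Step 2 (the proposed new method). The ee may be low, or the chalcone/flavanone equilibrium may cap conversion. The fallback uses known chemistry, sets out from 3 and comes back at 5. Chalcone 3 is cyclised without stereocontrol (NaOAc, EtOH, reflux) to the racemic flavanone rac-7-(benzyloxy)-2-[3,4-bis(benzyloxy)phenyl]-2,3-dihydro-4H-chromen-4-one F1. F1 is then resolved kinetically by Noyori-type asymmetric transfer hydrogenation (RuCl(p-cymene)[(S,S)-TsDPEN] 1 mol%, HCO2H/Et3N 5:2, EtOAc, rt, stopped near 50% conversion). The (2S) enantiomer is the matched one and is reduced straight to 5, so step 3 is skipped. The unreacted (2R)-7-(benzyloxy)-2-[3,4-bis(benzyloxy)phenyl]-2,3-dihydro-4H-chromen-4-one F2 is racemised back to F1 with NaOAc/EtOH (through 3) and recycled.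

Step 3. The 7-alkoxyflavan-4-ol 5 is acid-labile and may dehydrate to the flav-3-ene on silica or on storage. The fallback sets out from 4 and comes back at 8. After the NaBH4 reduction the crude alcohol 5 is not chromatographed but stirred in dry MeOH with PPTS (10 mol%, 0 °C → rt). This traps it as the bench-stable (2S)-7-(benzyloxy)-2-[3,4-bis(benzyloxy)phenyl]-4-methoxy-3,4-dihydro-2H-chromene F3 (both C4 epimers are usable). F3 is taken through the step 4 conditions in place of 5 and ionises to the same cation 7.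

Step 4. Free catechin may give too much 4α epimer, 4→6 regioisomer or 6,8-bis-alkylation, and the cation may eliminate to the flav-3-ene and disproportionate. The fallback sets out from 6 (with 5) and comes back at 9. Catechin is benzylated on its four phenols (BnBr, K2CO3, DMF, 0 °C → rt) to (2R,3S)-5,7-bis(benzyloxy)-2-[3,4-bis(benzyloxy)phenyl]-3,4-dihydro-2H-chromen-3-ol F4, a C8-selective nucleophile. F4 (3 equiv) is coupled with 5 under TMSOTf (0.2 equiv) in CH2Cl2 at −78 → −40 °C to give (2R,3S)-5,7-bis(benzyloxy)-8-{(2S,4R)-7-(benzyloxy)-2-[3,4-bis(benzyloxy)phenyl]-3,4-dihydro-2H-chromen-4-yl}-2-[3,4-bis(benzyloxy)phenyl]-3,4-dihydro-2H-chromen-3-ol F5. Hydrogenolysis of all seven benzyl ethers (H2, Pd(OH)2/C, THF/MeOH) then gives 9 directly.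

**Further compounds**
F1 | step 2 | rac-7-(benzyloxy)-2-[3,4-bis(benzyloxy)phenyl]-2,3-dihydro-4H-chromen-4-one | c1ccccc1COc1ccc2c(c1)OC(c1ccc(OCc3ccccc3)c(OCc3ccccc3)c1)CC2=O
F2 | step 2 | (2R)-7-(benzyloxy)-2-[3,4-bis(benzyloxy)phenyl]-2,3-dihydro-4H-chromen-4-one | c1ccccc1COc1ccc2c(c1)O[C@@H](c1ccc(OCc3ccccc3)c(OCc3ccccc3)c1)CC2=O
F3 | step 3 | (2S)-7-(benzyloxy)-2-[3,4-bis(benzyloxy)phenyl]-4-methoxy-3,4-dihydro-2H-chromene (C4 epimers) | c1ccccc1COc1ccc2c(c1)O[C@H](c1ccc(OCc3ccccc3)c(OCc3ccccc3)c1)CC2OC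
F4 | step 4 | (2R,3S)-5,7-bis(benzyloxy)-2-[3,4-bis(benzyloxy)phenyl]-3,4-dihydro-2H-chromen-3-ol | O[C@H]1Cc2c(OCc3ccccc3)cc(OCc3ccccc3)cc2O[C@@H]1c1ccc(OCc2ccccc2)c(OCc2ccccc2)c1
F5 | step 4 | (2R,3S)-5,7-bis(benzyloxy)-8-{(2S,4R)-7-(benzyloxy)-2-[3,4-bis(benzyloxy)phenyl]-3,4-dihydro-2H-chromen-4-yl}-2-[3,4-bis(benzyloxy)phenyl]-3,4-dihydro-2H-chromen-3-ol | c1ccccc1COc1ccc2c(c1)O[C@H](c1ccc(OCc3ccccc3)c(OCc3ccccc3)c1)C[C@H]2c1c(OCc3ccccc3)cc(OCc3ccccc3)c2c1O[C@H](c1ccc(OCc3ccccc3)c(OCc3ccccc3)c1)[C@@H](O)C2
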